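I passed over the early hours of this flask, in which D was taken up while Z filled, and looked for what stops changing after them; the problem stood thus:

    E ⇌ Z, rate k1*(csat - [Z]) (k1 = 6.4 × 10⁻⁴ s⁻¹, csat = 200 mM)
    D + Z ⇌ D.Z (K2 = 140 M⁻¹, k2 = 0.0033 M⁻¹ s⁻¹)
    D → G (k3 = 5.0 × 10⁻⁵ s⁻¹)
    Q ⇌ D.Z, rate k4*(cs4 - [D.Z]) while solid is left; crystals form when [D.Z] > cs4 (cs4 = 0.20 M, k4 = 0.0012 s⁻¹)
    D.Z ⇌ J (K5 = 1.4, k5 = 9.2 × 10⁻⁶ s⁻¹)

D 0.50 M; E 200 mM (held); time 50 h

- amounts and yields of D.Z count Q too
- given per volume of solution although it is solid: Q
- at the start none of Z is dissolved
- run time (flask): 50 h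

1. the D.Z and Q together standing at 50 h, as a percentage of the D charged
2. concentration of Z in solution at 5.0 h, in percent of saturation
3. the change that raises the amount of D.Z and Q together at 50 h, in percent of the D charged most ("none" if none brings more than 2 percentage points) (Thursday's / Friday's / Saturday's / Tuesday's / none)
4. amount of D.Z and Q together at 50 h, in percent of the D charged, after Saturday's

- Thursday's: doubling the solubility in step 4, all else as stated
- Friday's: doubling the dissolution coefficient of step 4, all else as stated
- Saturday's: doubling the saturation concentration of E, all else as stated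
- Tuesday's: doubling the transfer coefficient of step 1, all else as stated

Refilling Z by the first step has a half-life of 0.301 h, short against the 3.9 h half-life of D by the third step, so once the D was taken up I froze [Z], the concentration of Z, at 200 mM. D.Z is then the resting state and D a passing form: D.Z releases D at the back constant 2.36 × 10⁻⁵ s⁻¹, and binding and the third step together remove D at 7.10 × 10⁻⁴ s⁻¹.

Their quotient is the free ratio r, the standing [D]/[D.Z], which came to 0.0332. While crystals stood, dissolved D.Z was held at 0.20 M, so I expected D at 6.64 mM, or 1.33% of the charge. That D feeds G, so binding runs net backward, and the Z it frees should lift [Z] by 0.519 mM, giving 100.3% of saturation. Saturday's change lowers r to 0.0172, so I looked to it first. My reckoning stopped there, without a figure for y or yb.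

The forecast gave 34% for y, 99.7% for sat, Saturday's as best and 45% for yb, holding that “Doubling csat halves the G losses”.

The simulation gave 32.9%, 100%, Saturday's with a gain of 11 percentage points, and 43.8%. The flask read D 1.33% at 5.00 h, as reckoned, and at 50.0 h, with Q at 0%, D 1.10% beside D.Z 32.9%, a reading of 0.0334 for r.

The neighbouring flask was charged with 2.0 M of D and read at 50.0 h. It still held Q at 45.7%, so dissolved D.Z stood at 0.20 M as before, and r put D at the same 6.64 mM. Against this larger charge that is 0.332%. The neighbouring flask read D 0.33%, with D.Z and Q together at 55.7%.

Its constants belong to no real substance; the run is a simulation.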